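**Plan**

Retrosynthesis: first the sulfate O–S bond and the ester, then the two side-chain C=C bonds (Wittig, cross-metathesis), the C8–CH3 bond and the ring A bond C8a–C1. The open chain is then cut at the allylsilane alkene on C1 (cross-metathesis), C2–butenyl (copper allylic substitution), C2–C3 (Stille) and C3=C4 (iodo-Wittig); ring B is cut at C4a–C8a and C5–C6 (Diels–Alder).
Forward: ring B is made first, the chain is grown from C4a, ring A is closed by the allylsilane–enone cyclisation, and C8-methyl, C7-OH, dienoate and sulfate follow.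
Enabling feature: C8a of ring B lies β to the oxygen-bearing C7 and is bonded to C1, which carries an alkenyl chain. C8a–C1 is therefore the bond between an enone β-carbon and the γ-carbon of an allylsilane; closing it builds ring A and leaves a vinyl group on C1 and a C7–C8 silyl enol ether.
Stereochemistry: C4a from the catalytic asymmetric Diels–Alder reaction; C2 from the chiral copper catalyst; C8a and C1 in the cyclisation, relayed from C4a and C2; C8 by enolate methylation anti to the C8a–C1 bond; C7 by a bulky hydride.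
Alkene geometry: Z-selective iodo-olefination, stereoretentive couplings, E-selective metathesis and Wittig reactions.

Key step: step 11

Remark: locants C1–C8a are those of the octalin of the target and are used for open-chain and bicyclic intermediates alike.
Remark: the target is taken as the free hydrogen sulfate carboxylic acid as drawn; it is released from its salt by brief cold acidification in the last step.

Step 1
Reactants: 1 methyl vinyl ketone
Product: 2 2-(triisopropylsilyloxy)buta-1,3-diene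
Conditions: i-Pr3SiOTf, Et3N, Et2O, 0 → 23 °C
Reagents that add atoms: triisopropylsilyl trifluoromethanesulfonate, CC(C)[Si](C(C)C)(C(C)C)OS(=O)(=O)C(F)(F)F
Why: Soft enolisation (O-silylation, then deprotonation of the methyl group by the amine) is the standard silyl dienol ether synthesis and gives the 2-silyloxydiene.

Step 2
Reactants: 2 2-(triisopropylsilyloxy)buta-1,3-diene; 3 2,2,2-trifluoroethyl acrylate
Product: 4 2,2,2-trifluoroethyl (1S)-4-(triisopropylsilyloxy)cyclohex-3-ene-1-carboxylate
Conditions: (R)-3,3-diphenyl-1-(o-tolyl)tetrahydro-1H,3H-pyrrolo[1,2-c][1,3,2]oxazaborole (20 mol %), Tf2NH (17 mol %), CH2Cl2, −40 °C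
Reagents that add atoms: none
Why: Enantioselective Diels–Alder reaction under chiral cationic oxazaborolidine catalysis closes ring B with the 1,4-regiochemistry dictated by the 2-silyloxy group; by analogy with the butadiene–acrylate case the (R)-catalyst should expose the acrylate face that gives the (S)-ester, which sets C4a.

Step 3
Reactants: 4 2,2,2-trifluoroethyl (1S)-4-(triisopropylsilyloxy)cyclohex-3-ene-1-carboxylate
Product: 5 [(1S)-4-(triisopropylsilyloxy)cyclohex-3-en-1-yl]methanol
Conditions: i-Bu2AlH (2.5 equiv), CH2Cl2, −78 → 0 °C; aq. potassium sodium tartrate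
Reagents that add atoms: none
Why: Aluminium hydride reduction of the activated ester to the primary alcohol leaves the hindered silyl enol ether and the stereocentre untouched.

Step 4
Reactants: 5 [(1S)-4-(triisopropylsilyloxy)cyclohex-3-en-1-yl]methanol
Product: 6 (1S)-4-(triisopropylsilyloxy)cyclohex-3-ene-1-carbaldehyde
Conditions: Dess–Martin periodinane, pyridine, CH2Cl2, 0 → 23 °C
Reagents that add atoms: none
Why: Buffered Dess–Martin oxidation gives the α-branched aldehyde without epimerisation or enol ether hydrolysis; the aldehyde is used at once.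

Step 5
Reactants: 6 (1S)-4-(triisopropylsilyloxy)cyclohex-3-ene-1-carbaldehyde
Product: 7 triisopropyl{[(4S)-4-[(1Z)-2-iodoprop-1-en-1-yl]cyclohex-1-en-1-yl]oxy}silane
Conditions: [EtPPh3]I, n-BuLi, THF, 23 °C; I2, −78 °C; NaN(SiMe3)2, −20 °C; then 6, −78 → −20 °C
Reagents that add atoms: ethyltriphenylphosphonium iodide, CC[P+](c1ccccc1)(c1ccccc1)c1ccccc1.[I-]; iodine, II
Why: Stork–Zhao-type Wittig olefination with the α-iodo ylide made in the flask is kinetically Z-selective and places iodine cis to the ring, which later fixes the cis relation of C2 and C4a across C3=C4.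

Step 6
Reactants: 7 triisopropyl{[(4S)-4-[(1Z)-2-iodoprop-1-en-1-yl]cyclohex-1-en-1-yl]oxy}silane; 8 (2E)-3-(tributylstannyl)prop-2-en-1-ol
Product: 9 (2E,4Z)-4-methyl-5-[(1S)-4-(triisopropylsilyloxy)cyclohex-3-en-1-yl]penta-2,4-dien-1-ol
Conditions: Pd2(dba)3 (5 mol %), AsPh3 (20 mol %), CuI (10 mol %), DMF, 23 °C
Reagents that add atoms: none
Why: Stille coupling forms the C2–C3 bond with retention of geometry at both alkenes and tolerates the free hydroxyl and the silyl enol ether.

Step 7
Reactants: 9 (2E,4Z)-4-methyl-5-[(1S)-4-(triisopropylsilyloxy)cyclohex-3-en-1-yl]penta-2,4-dien-1-ol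
Product: 10 diethyl (2E,4Z)-4-methyl-5-[(1S)-4-(triisopropylsilyloxy)cyclohex-3-en-1-yl]penta-2,4-dien-1-yl phosphate
Conditions: ClP(O)(OEt)2, Et3N, DMAP (cat.), CH2Cl2, 0 °C
Reagents that add atoms: diethyl chlorophosphate, CCOP(=O)(Cl)OCC
Why: Phosphorylation of the primary allylic alcohol installs the leaving group for copper-mediated allylic substitution; the phosphate is used without prolonged storage.

Step 8
Reactants: 10 diethyl (2E,4Z)-4-methyl-5-[(1S)-4-(triisopropylsilyloxy)cyclohex-3-en-1-yl]penta-2,4-dien-1-yl phosphate; 11 2-[(2Z)-but-2-en-2-yl]-4,4,5,5-tetramethyl-1,3,2-dioxaborolane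
Product: 12 triisopropyl{[(4S)-4-[(1Z,3R,4E)-3-ethenyl-2,4-dimethylhexa-1,4-dien-1-yl]cyclohex-1-en-1-yl]oxy}silane
Conditions: 11 (1.5 equiv), CuCl (5 mol %), 1-(2,6-diisopropylphenyl)-4,5-diphenyl-3-(2-sulfonatophenyl)-4,5-dihydroimidazolium inner salt (one antipode, 5.5 mol %), NaOMe (1.5 equiv), THF, 23 → 50 °C
Reagents that add atoms: none
Why: Copper-catalysed enantioselective allylic substitution (SN2′) with an alkenylboronate: methoxide-promoted boron-to-copper transmetalation gives a carbene–copper alkenyl that should add at the γ-carbon C2 (the ε-carbon is shielded by the ring), and the ligand antipode that addresses the Si face of C2 is used so that the catalyst, not the remote C4a centre, sets (R)-C2.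

Step 9
Reactants: 12 triisopropyl{[(4S)-4-[(1Z,3R,4E)-3-ethenyl-2,4-dimethylhexa-1,4-dien-1-yl]cyclohex-1-en-1-yl]oxy}silane
Product: 14 (4S)-4-[(1Z,3R,4E)-3-ethenyl-2,4-dimethylhexa-1,4-dien-1-yl]cyclohex-2-en-1-one, via α-phenylselanyl ketone 13 (not isolated)
Conditions: PhSeCl (1.05 equiv), CH2Cl2, −78 °C; then pyridine, 30% aq. H2O2, 0 → 23 °C
Reagents that add atoms: none
Why: Electrophilic selenenylation of the silyl enol ether fixes selenium at C8, and selenoxide syn-elimination, which can only take hydrogen from C8a, gives the C8=C8a enone regiospecifically without a metal hydride that could isomerise the skipped triene.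

Step 10
Reactants: 14 (4S)-4-[(1Z,3R,4E)-3-ethenyl-2,4-dimethylhexa-1,4-dien-1-yl]cyclohex-2-en-1-one; 15 allyltrimethylsilane
Product: 16 (4S)-4-[(1Z,3R,4E)-3-[(2E)-but-2-en-2-yl]-2-methyl-6-(trimethylsilyl)hexa-1,4-dien-1-yl]cyclohex-2-en-1-one
Conditions: 15 (8 equiv), second-generation Hoveyda–Grubbs catalyst [RuCl2(H2IMes)(=CH–C6H4-2-O-i-Pr)] (10 mol %), CH2Cl2, 40 °C
Reagents that add atoms: none
Why: Olefin cross-metathesis engages only the monosubstituted alkene, the branched allylic carbon should favour the E-allylsilane, and the trisubstituted alkenes and the cyclic enone should stay out of the reaction.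

Step 11
Reactants: 16 (4S)-4-[(1Z,3R,4E)-3-[(2E)-but-2-en-2-yl]-2-methyl-6-(trimethylsilyl)hexa-1,4-dien-1-yl]cyclohex-2-en-1-one
Product: 17 (1S,2R,4aS,8aR)-2-[(2E)-but-2-en-2-yl]-1-ethenyl-3-methyl-7-(trimethylsilyloxy)-1,2,4a,5,6,8a-hexahydronaphthalene
Conditions: Me3SiNTf2 (10 mol %), 2,6-di-tert-butyl-4-methylpyridine (10 mol %), CH2Cl2, −78 → −40 °C; Et3N, pentane, filtration
Reagents that add atoms: none
Why: This is an intramolecular Hosomi–Sakurai conjugate addition in its silyl-catalysed form, as known for allylsilanes tethered to cyclohexenones: the silyl cation binds the enone oxygen, the allylsilane γ-carbon C1 attacks the β-carbon C8a, and the β-silyl cation gives up its silyl group to the triflimide or to the next enone, so the C7–C8 trimethylsilyl enol ether forms as an isomer of 16 and the catalyst turns over. Ring A closes in a 6-exo-trig mode, the enone C=C being exocyclic to the new ring. C8a: the three-atom tether sits pseudo-equatorial on C4a and can reach only the same face of C8a, along the stereoelectronically preferred axial trajectory, which gives the cis ring fusion. C1: in the chair-like transition state the butenyl group on C2 lies pseudo-axial to escape A1,2 strain with the C3 methyl group, and the allylsilane reacts through the face that places the nascent vinyl group equatorial, because the axial position would run into C5; vinyl and butenyl therefore end up cis. The step needs the cis fusion and this 1,2-cis relation, and both are secured by the preset C4a and C2 centres, while the hindered pyridine keeps traces of acid from protodesilylating the allylsilane or the product.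

Step 12
Reactants: 17 (1S,2R,4aS,8aR)-2-[(2E)-but-2-en-2-yl]-1-ethenyl-3-methyl-7-(trimethylsilyloxy)-1,2,4a,5,6,8a-hexahydronaphthalene
Product: 19 (1S,2R,4aS,8R,8aR)-2-[(2E)-but-2-en-2-yl]-1-ethenyl-3,8-dimethyl-1,2,4a,5,6,8a-hexahydronaphthalen-7(8H)-one, via lithium enolate 18 (not isolated)
Conditions: MeLi, THF, 0 °C; then MeI, DMPU, −78 → −20 °C
Reagents that add atoms: iodomethane, CI
Why: Methyllithium cleaves the silyl enol ether to the regiodefined lithium enolate, whose alkylation should occur by axial attack on the convex face, anti to the axial C8a–C1 bond, to give (8R).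

Step 13
Reactants: 19 (1S,2R,4aS,8R,8aR)-2-[(2E)-but-2-en-2-yl]-1-ethenyl-3,8-dimethyl-1,2,4a,5,6,8a-hexahydronaphthalen-7(8H)-one
Product: 20 (1S,2R,4aS,7S,8R,8aR)-2-[(2E)-but-2-en-2-yl]-1-ethenyl-3,8-dimethyl-1,2,4a,5,6,7,8,8a-octahydronaphthalen-7-ol
Conditions: LiBH(s-Bu)3, THF, −78 °C; then H2O
Reagents that add atoms: none
Why: Reduction with a bulky trialkylborohydride should proceed through the chair that carries the C8 methyl group equatorial (the other chair is shielded on both faces) by equatorial hydride approach, giving the axial (7S)-alcohol cis to the methyl group.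

Step 14
Reactants: 20 (1S,2R,4aS,7S,8R,8aR)-2-[(2E)-but-2-en-2-yl]-1-ethenyl-3,8-dimethyl-1,2,4a,5,6,7,8,8a-octahydronaphthalen-7-ol; 21 (E)-crotonaldehyde
Product: 22 (2E)-3-[(1S,2R,4aS,7S,8R,8aR)-2-[(2E)-but-2-en-2-yl]-7-hydroxy-3,8-dimethyl-1,2,4a,5,6,7,8,8a-octahydronaphthalen-1-yl]prop-2-enal
Conditions: 21 (10 equiv), second-generation Hoveyda–Grubbs catalyst [RuCl2(H2IMes)(=CH–C6H4-2-O-i-Pr)] (10 mol %), CH2Cl2, 40 °C
Reagents that add atoms: none
Why: Cross-metathesis of the only terminal alkene with crotonaldehyde gives the E-enal; the trisubstituted alkenes do not react and the free hydroxyl is tolerated.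

Step 15
Reactants: 22 (2E)-3-[(1S,2R,4aS,7S,8R,8aR)-2-[(2E)-but-2-en-2-yl]-7-hydroxy-3,8-dimethyl-1,2,4a,5,6,7,8,8a-octahydronaphthalen-1-yl]prop-2-enal; 23 methyl (triphenylphosphoranylidene)acetate
Product: 24 methyl (2E,4E)-5-[(1S,2R,4aS,7S,8R,8aR)-2-[(2E)-but-2-en-2-yl]-7-hydroxy-3,8-dimethyl-1,2,4a,5,6,7,8,8a-octahydronaphthalen-1-yl]penta-2,4-dienoate
Conditions: 23, CH2Cl2, 23 °C
Reagents that add atoms: none
Why: Wittig olefination with the stabilised ylide extends the enal to the (2E,4E)-dienoate with high E selectivity and needs no base.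

Step 16
Reactants: 24 methyl (2E,4E)-5-[(1S,2R,4aS,7S,8R,8aR)-2-[(2E)-but-2-en-2-yl]-7-hydroxy-3,8-dimethyl-1,2,4a,5,6,7,8,8a-octahydronaphthalen-1-yl]penta-2,4-dienoate
Product: 25 pyridinium salt of the C7 sulfate monoester of 24
Conditions: SO3·pyridine, pyridine, 23 → 50 °C
Reagents that add atoms: sulfur trioxide–pyridine complex, [O-]S(=O)(=O)[n+]1ccccc1
Why: O-Sulfation of the secondary alcohol with the sulfur trioxide–amine complex does not break the C7–O bond, so the configuration is retained.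

Step 17
Reactants: 25 pyridinium salt of the C7 sulfate monoester of 24
Product: 27 (2E,4E)-5-[(1S,2R,4aS,7S,8R,8aR)-2-[(2E)-but-2-en-2-yl]-3,8-dimethyl-7-(sulfooxy)-1,2,4a,5,6,7,8,8a-octahydronaphthalen-1-yl]penta-2,4-dienoic acid, via dilithium salt 26 (not isolated)
Conditions: LiOH, THF/MeOH/H2O, 23 °C; then 1 M HCl, 0 °C, to pH 2–3; C18 desalting
Reagents that add atoms: lithium hydroxide, [Li+].[OH-]
Why: Saponification of the methyl ester by hydroxide (BAc2) spares the sulfate monoester anion, which resists base, and brief cold acidification gives the free acid.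

**Compound list**

1 | methyl vinyl ketone | CC(=O)C=C | starting material
2 | 2-(triisopropylsilyloxy)buta-1,3-diene | C=CC(=C)O[Si](C(C)C)(C(C)C)C(C)C | intermediate
3 | 2,2,2-trifluoroethyl acrylate | C=CC(=O)OCC(F)(F)F | starting material
4 | 2,2,2-trifluoroethyl (1S)-4-(triisopropylsilyloxy)cyclohex-3-ene-1-carboxylate | O=C(OCC(F)(F)F)[C@@H]1CC=C(O[Si](C(C)C)(C(C)C)C(C)C)CC1 | intermediate
5 | [(1S)-4-(triisopropylsilyloxy)cyclohex-3-en-1-yl]methanol | OC[C@@H]1CC=C(O[Si](C(C)C)(C(C)C)C(C)C)CC1 | intermediate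
6 | (1S)-4-(triisopropylsilyloxy)cyclohex-3-ene-1-carbaldehyde | O=C[C@@H]1CC=C(O[Si](C(C)C)(C(C)C)C(C)C)CC1 | intermediate
7 | triisopropyl{[(4S)-4-[(1Z)-2-iodoprop-1-en-1-yl]cyclohex-1-en-1-yl]oxy}silane (iodine cis to the ring) | C/C(I)=C/[C@@H]1CC=C(O[Si](C(C)C)(C(C)C)C(C)C)CC1 | intermediate
8 | (2E)-3-(tributylstannyl)prop-2-en-1-ol | OC/C=C/[Sn](CCCC)(CCCC)CCCC | starting material
9 | (2E,4Z)-4-methyl-5-[(1S)-4-(triisopropylsilyloxy)cyclohex-3-en-1-yl]penta-2,4-dien-1-ol | OC/C=C/C(C)=C\[C@@H]1CC=C(O[Si](C(C)C)(C(C)C)C(C)C)CC1 | intermediate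
10 | diethyl (2E,4Z)-4-methyl-5-[(1S)-4-(triisopropylsilyloxy)cyclohex-3-en-1-yl]penta-2,4-dien-1-yl phosphate | CCOP(=O)(OCC)OC/C=C/C(C)=C\[C@@H]1CC=C(O[Si](C(C)C)(C(C)C)C(C)C)CC1 | intermediate
11 | 2-[(2Z)-but-2-en-2-yl]-4,4,5,5-tetramethyl-1,3,2-dioxaborolane (the two methyl groups cis) | C/C=C(\C)B1OC(C)(C)C(C)(C)O1 | starting material
12 | triisopropyl{[(4S)-4-[(1Z,3R,4E)-3-ethenyl-2,4-dimethylhexa-1,4-dien-1-yl]cyclohex-1-en-1-yl]oxy}silane | C/C=C(\C)[C@@H](C=C)/C(C)=C\[C@@H]1CC=C(O[Si](C(C)C)(C(C)C)C(C)C)CC1 | intermediate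
13 | (4S)-4-[(1Z,3R,4E)-3-ethenyl-2,4-dimethylhexa-1,4-dien-1-yl]-2-(phenylselanyl)cyclohexan-1-one (both epimers at the selenium-bearing carbon) | C/C=C(\C)[C@@H](C=C)/C(C)=C\[C@H]1CCC(=O)C([Se]c2ccccc2)C1 | intermediate
14 | (4S)-4-[(1Z,3R,4E)-3-ethenyl-2,4-dimethylhexa-1,4-dien-1-yl]cyclohex-2-en-1-one | C/C=C(\C)[C@@H](C=C)/C(C)=C\[C@H]1CCC(=O)C=C1 | intermediate
15 | allyltrimethylsilane | C=CC[Si](C)(C)C | starting material
16 | (4S)-4-[(1Z,3R,4E)-3-[(2E)-but-2-en-2-yl]-2-methyl-6-(trimethylsilyl)hexa-1,4-dien-1-yl]cyclohex-2-en-1-one | C/C=C(\C)[C@@H](/C=C/C[Si](C)(C)C)/C(C)=C\[C@H]1CCC(=O)C=C1 | intermediate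
17 | (1S,2R,4aS,8aR)-2-[(2E)-but-2-en-2-yl]-1-ethenyl-3-methyl-7-(trimethylsilyloxy)-1,2,4a,5,6,8a-hexahydronaphthalene | C/C=C(\C)[C@@H]1C(C)=C[C@H]2CCC(O[Si](C)(C)C)=C[C@H]2[C@@H]1C=C | intermediate
18 | lithium (1S,2R,4aS,8aR)-2-[(2E)-but-2-en-2-yl]-1-ethenyl-3-methyl-1,2,4a,5,6,8a-hexahydronaphthalen-7-olate | C/C=C(\C)[C@@H]1C(C)=C[C@H]2CCC(O[Li])=C[C@H]2[C@@H]1C=C | intermediate
19 | (1S,2R,4aS,8R,8aR)-2-[(2E)-but-2-en-2-yl]-1-ethenyl-3,8-dimethyl-1,2,4a,5,6,8a-hexahydronaphthalen-7(8H)-one | C/C=C(\C)[C@@H]1C(C)=C[C@H]2CCC(=O)[C@H](C)[C@H]2[C@@H]1C=C | intermediate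
20 | (1S,2R,4aS,7S,8R,8aR)-2-[(2E)-but-2-en-2-yl]-1-ethenyl-3,8-dimethyl-1,2,4a,5,6,7,8,8a-octahydronaphthalen-7-ol | C/C=C(\C)[C@@H]1C(C)=C[C@H]2CC[C@H](O)[C@H](C)[C@H]2[C@@H]1C=C | intermediate
21 | (E)-crotonaldehyde | C/C=C/C=O | starting material
22 | (2E)-3-[(1S,2R,4aS,7S,8R,8aR)-2-[(2E)-but-2-en-2-yl]-7-hydroxy-3,8-dimethyl-1,2,4a,5,6,7,8,8a-octahydronaphthalen-1-yl]prop-2-enal | C/C=C(\C)[C@@H]1C(C)=C[C@H]2CC[C@H](O)[C@H](C)[C@H]2[C@@H]1/C=C/C=O | intermediate
23 | methyl (triphenylphosphoranylidene)acetate | COC(=O)C=P(c1ccccc1)(c1ccccc1)c1ccccc1 | starting material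
24 | methyl (2E,4E)-5-[(1S,2R,4aS,7S,8R,8aR)-2-[(2E)-but-2-en-2-yl]-7-hydroxy-3,8-dimethyl-1,2,4a,5,6,7,8,8a-octahydronaphthalen-1-yl]penta-2,4-dienoate | C/C=C(\C)[C@@H]1C(C)=C[C@H]2CC[C@H](O)[C@H](C)[C@H]2[C@@H]1/C=C/C=C/C(=O)OC | intermediate
25 | pyridinium salt of the C7 sulfate monoester of 24 | C/C=C(\C)[C@@H]1C(C)=C[C@H]2CC[C@H](OS(=O)(=O)[O-])[C@H](C)[C@H]2[C@@H]1/C=C/C=C/C(=O)OC.c1cc[nH+]cc1 | intermediate
26 | dilithium salt of the target (carboxylate and sulfate) | C/C=C(\C)[C@@H]1C(C)=C[C@H]2CC[C@H](OS(=O)(=O)[O-])[C@H](C)[C@H]2[C@@H]1/C=C/C=C/C(=O)[O-].[Li+].[Li+] | intermediate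
27 | (2E,4E)-5-[(1S,2R,4aS,7S,8R,8aR)-2-[(2E)-but-2-en-2-yl]-3,8-dimethyl-7-(sulfooxy)-1,2,4a,5,6,7,8,8a-octahydronaphthalen-1-yl]penta-2,4-dienoic acid | C/C=C(\C)[C@@H]1C(C)=C[C@H]2CC[C@H](OS(=O)(=O)O)[C@H](C)[C@H]2[C@@H]1/C=C/C=C/C(=O)O | target

**Step count**

Total steps: 17. Longest linear sequence: 17 (steps 1–17, from methyl vinyl ketone).

**Steps most likely to fail**

Step 8. The copper alkenyl may add at the α- or ε-carbon of the conjugated phosphate instead of at C2. Facial control may also be weak because C2 is flanked by a fully substituted alkene carbon, and transmetalation of the α-branched boronate may be slow. The fallback sets out from vinyl iodide 7 and comes back at triene 12; it forms the C2–C3 bond instead of the C2–butenyl bond.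
- Iodine–lithium exchange on 7 (t-BuLi, Et2O, −78 °C) and quenching with 2-isopropoxy-4,4,5,5-tetramethyl-1,3,2-dioxaborolane would give the ring-bearing pinacol alkenylboronate F1, with boron cis to the ring.
- Tiglaldehyde would be homologated with triethyl phosphonoacetate (NaH, THF; Horner–Wadsworth–Emmons) to ethyl (2E,4E)-4-methylhexa-2,4-dienoate F2, reduced with i-Bu2AlH to (2E,4E)-4-methylhexa-2,4-dien-1-ol F3, and phosphorylated to the diethyl dienyl phosphate F4.
- In F4 the γ-carbon carries only the small butenyl group and the ε-carbon is blocked by two methyl groups. F1 and an excess of F4 would be coupled under the same copper catalysis, now with the ligand antipode that addresses the Re face of C3 of F4, to return to 12.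

Step 11. Silyl turnover may stall if traces of water quench the silyl cation. The allylsilane may be protodesilylated, the silylated enone may lose its γ-proton to give a dienol ether, or the allylsilane face selection at C1 may be incomplete. The fallback sets out from 16 and comes back at 17.
- Stoichiometric TiCl4 (CH2Cl2, −78 °C) would drive the same C8a–C1 closure through a titanium enolate; aqueous work-up would give the cis-fused C7 ketone F5.
- The enol ether would then be regenerated by equilibrating enol silylation (Me3SiCl, Et3N, DMF, 80 °C). Cis-fused 2-decalones enolise preferentially toward the ring fusion, so this should deliver the C7–C8 isomer 17.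

Step 10. Metathesis at a vinyl group on a tertiary, doubly allylic carbon may be slow. During long reaction times the catalyst may be diverted by the enone (secondary metathesis, hydride-mediated isomerisation of the skipped triene or of C4a), and the E/Z ratio may be modest. The fallback sets out from 12 and comes back at 16; the metathesis is moved to the carbonyl-free stage.
- Cross-metathesis of 12 with 15 under the same ruthenium catalyst would give the allylsilane silyl enol ether F6.
- PhSeCl (1.0 equiv, CH2Cl2, −78 °C) would then selenenylate the enol ether, which is far more nucleophilic than the allylsilane, to the α-phenylselanyl ketone F7.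
- H2O2/pyridine (0 °C) would trigger selenoxide syn-elimination toward C8a and give 16.

Further compounds
F1 | step 8 | 2-[(1E)-1-{(1S)-4-(triisopropylsilyloxy)cyclohex-3-en-1-yl}prop-1-en-2-yl]-4,4,5,5-tetramethyl-1,3,2-dioxaborolane (boron cis to the ring) | C/C(B1OC(C)(C)C(C)(C)O1)=C/[C@@H]1CC=C(O[Si](C(C)C)(C(C)C)C(C)C)CC1
F2 | step 8 | ethyl (2E,4E)-4-methylhexa-2,4-dienoate | C/C=C(\C)/C=C/C(=O)OCC
F3 | step 8 | (2E,4E)-4-methylhexa-2,4-dien-1-ol | C/C=C(\C)/C=C/CO
F4 | step 8 | diethyl (2E,4E)-4-methylhexa-2,4-dien-1-yl phosphate | C/C=C(\C)/C=C/COP(=O)(OCC)OCC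
F5 | step 11 | (1S,2R,4aS,8aR)-2-[(2E)-but-2-en-2-yl]-1-ethenyl-3-methyl-1,2,4a,5,6,8a-hexahydronaphthalen-7(8H)-one | C/C=C(\C)[C@@H]1C(C)=C[C@H]2CCC(=O)C[C@H]2[C@@H]1C=C
F6 | step 10 | triisopropyl{[(4S)-4-[(1Z,3R,4E)-3-[(2E)-but-2-en-2-yl]-2-methyl-6-(trimethylsilyl)hexa-1,4-dien-1-yl]cyclohex-1-en-1-yl]oxy}silane | C/C=C(\C)[C@@H](/C=C/C[Si](C)(C)C)/C(C)=C\[C@@H]1CC=C(O[Si](C(C)C)(C(C)C)C(C)C)CC1
F7 | step 10 | (4S)-4-[(1Z,3R,4E)-3-[(2E)-but-2-en-2-yl]-2-methyl-6-(trimethylsilyl)hexa-1,4-dien-1-yl]-2-(phenylselanyl)cyclohexan-1-one (both epimers at the selenium-bearing carbon) | C/C=C(\C)[C@@H](/C=C/C[Si](C)(C)C)/C(C)=C\[C@H]1CCC(=O)C([Se]c2ccccc2)C1
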